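**Plan**

- Numbering: ring C1 (allylic CH–OAc), C2=C3(CH3), C4, C5, C6=C7(C7′O2H), C8, C9 (CH–OAc), C10 (CH–iPr); C11 is the isopropyl CH and C12 one of its methyls.
- Enabling feature: the isopropyl-bearing C10 is bonded to the allylic carbinol C1 (next to C2=C3). With C11=C12 in place of the isopropyl, the array C1(OH)–C10–C11=C12 is what a [2,3]-Wittig shift of an allyl ether C1–O–C12–C11=C10 leaves behind. Because C2=C3 and C6=C7 are both ring-cis, the 13-membered ether (ring: O, C1–C12) that holds them is unstrained.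
- Cuts (retro): C7′ acid, acetates and isopropyl back to an isopropenyl diol; C1–C10 by retro-[2,3]-Wittig (O–C12 restored) to the 13-membered bis-allylic ether; O–C12 (Williamson); C6=C7 (aldol–elimination); C9–C10 (acylation of a Z-alkenylzinc).
- Forward: propargyl alcohol gives the Z-iodoalkene (C10–C12), which is acylated with a succinyl unit (C7′, C7–C9). Aldol–dehydration with the neryl-acetate-derived C1–C6 aldehyde joins the chain at C6=C7. O-alkylation closes the 13-membered ring, which is then contracted to the ten-membered carbocycle, the only carbocycle formed.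
- Stereochemistry: C9 by CBS reduction; C10 and C1 in the Wittig shift (C10 anti to the C9–OSi bond on the Z alkene, C1 from the Z geometry of C10=C11); C2=C3 from neryl acetate, C6=C7 by E1cB elimination, C10=C11 by anti-carbomagnesiation.

Key step: step 15

Remark: the C1 carbanion is made by direct lithiation of the ring ether; a C1-stannyl trigger is not used because the α-stannyl allylic alkoxide it needs cannot be O-alkylated reliably (it reverts to enal and stannyl anion), and the C7′ oxygen is carried as a lithium alkoxide so that only C1 and C12 offer α-oxy allylic C–H bonds.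

Abbreviations: TBS = tert-butyldimethylsilyl; DMTr = bis(4-methoxyphenyl)(phenyl)methyl; the locants C1–C12 and C7′ of the plan are used throughout. The CIP descriptor at C10 changes from R to S when C9–OTBS becomes C9–OH or C9–OAc; the configuration does not change.

**Route**

Step 1
Reactants: 1 propargyl alcohol
Product: 3 (Z)-3-iodo-2-methylprop-2-en-1-ol, via alkenylmagnesium alkoxide 2 (not isolated)
Conditions: MeMgBr (2.5 equiv), CuI (10 mol%), THF, −10 °C → rt; then I2, −10 → 0 °C
Reagents that add atoms: methylmagnesium bromide, C[Mg]Br; iodine, II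
Why: Copper-catalysed anti-carbomagnesiation of the propargylic magnesium alkoxide adds methyl to C11 and places magnesium on C10 cis to the CH2O group in a five-membered chelate, and iodinolysis with retention should give the Z iodoalkene that later fixes the C10=C11 geometry.

Step 2
Reactants: 3 (Z)-3-iodo-2-methylprop-2-en-1-ol
Product: 4 (Z)-3-iodo-2-methylallyl TBS ether
Conditions: TBSCl, imidazole, CH2Cl2, rt
Reagents that add atoms: tert-butyldimethylsilyl chloride, CC(C)(C)[Si](C)(C)Cl
Why: Routine silylation of a primary allylic alcohol (silyl ether formation) masks C12–OH for the metalation that follows.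

Step 3
Reactants: 4 (Z)-3-iodo-2-methylallyl TBS ether; 5 methyl 4-chloro-4-oxobutanoate
Product: 8 methyl (Z)-7-(TBS-oxy)-6-methyl-4-oxohept-5-enoate, via alkenyllithium 6 (not isolated), via alkenylzinc chloride 7 (not isolated)
Conditions: t-BuLi (2.1 equiv), Et2O, −78 °C; ZnCl2, THF, −78 → 0 °C; then 5, Pd(PPh3)4 (5 mol%), 0 °C → rt
Reagents that add atoms: none
Why: Iodine–lithium exchange with retention of configuration, transmetalation to zinc and palladium-catalysed Negishi acylation should form the C9–C10 bond as the Z enone without attack on the methyl ester, ether at −78 °C being used to suppress O-to-C silyl migration in 6.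

Step 4
Reactants: 8 methyl (Z)-7-(TBS-oxy)-6-methyl-4-oxohept-5-enoate
Product: 9 methyl (4R,5Z)-7-(TBS-oxy)-4-hydroxy-6-methylhept-5-enoate
Conditions: (S)-Me-CBS oxazaborolidine (20 mol%), BH3·SMe2, THF, −30 °C; MeOH quench
Reagents that add atoms: none
Why: Corey–Bakshi–Shibata reduction, in which the alkenyl group acts as the large ketone substituent, should give the (R)-carbinol at C9 by reagent control, the ester and the trisubstituted alkene being inert to borane at this temperature.

Step 5
Reactants: 9 methyl (4R,5Z)-7-(TBS-oxy)-4-hydroxy-6-methylhept-5-enoate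
Product: 10 methyl (4R,5Z)-4,7-bis(TBS-oxy)-6-methylhept-5-enoate
Conditions: TBSOTf, 2,6-lutidine, CH2Cl2, −78 °C
Reagents that add atoms: tert-butyldimethylsilyl triflate, CC(C)(C)[Si](C)(C)OS(=O)(=O)C(F)(F)F
Why: Silylation with the silyl triflate at −78 °C is faster than lactonisation of the γ-hydroxy ester and protects C9–OH as the TBS ether that later directs the facial course of the key step.

Step 6
Reactants: 11 neryl acetate
Product: 12 (2Z)-6,7-epoxy-3,7-dimethyloct-2-en-1-yl acetate (racemic epoxide)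
Conditions: mCPBA (1.05 equiv), NaHCO3, CH2Cl2, 0 °C
Reagents that add atoms: 3-chloroperoxybenzoic acid, OOC(=O)c1cccc(Cl)c1
Why: Prilezhaev epoxidation should take place at the electron-rich remote trisubstituted alkene because the C2=C3 alkene is deactivated by the allylic acetate, the epoxide stereocentre being lost in the next step.

Step 7
Reactants: 12 (2Z)-6,7-epoxy-3,7-dimethyloct-2-en-1-yl acetate
Product: 13 (2Z)-3-methyl-6-oxohex-2-en-1-yl acetate (C1–C6 aldehyde)
Conditions: H5IO6, THF–H2O, 0 °C → rt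
Reagents that add atoms: none
Why: Periodic acid hydrolyses the epoxide and cleaves the resulting glycol (Malaprade cleavage) to the C6 aldehyde and acetone without touching the Z allylic acetate.

Step 8
Reactants: 10 methyl (4R,5Z)-4,7-bis(TBS-oxy)-6-methylhept-5-enoate; 13 (2Z)-3-methyl-6-oxohex-2-en-1-yl acetate
Product: 15 methyl (6Z)-8-acetoxy-2-[(2R,3Z)-2,5-bis(TBS-oxy)-4-methylpent-3-en-1-yl]-3-hydroxy-6-methyloct-6-enoate (C6/C7 diastereomer mixture), via lithium enolate 14 (not isolated)
Conditions: LDA (1.05 equiv), THF, −78 °C; then 13, −78 °C; aq. NH4Cl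
Reagents that add atoms: none
Why: Aldol addition of the lithium ester enolate at −78 °C forms the C6–C7 bond faster than the enolate can attack the acetate, and the two new stereocentres, formed as a mixture, are removed in step 9.

Step 9
Reactants: 15 aldol adduct
Product: 17 methyl (2E,6Z)-8-acetoxy-2-[(2R,3Z)-2,5-bis(TBS-oxy)-4-methylpent-3-en-1-yl]-6-methylocta-2,6-dienoate, via C6 mesylate 16 (not isolated)
Conditions: MsCl, Et3N, CH2Cl2, 0 °C; then DBU, rt
Reagents that add atoms: none
Why: Mesylation followed by DBU-induced E1cB elimination should give the thermodynamically preferred E 2-alkylidene ester, in which C5 is cis to C8 and trans to the ester, from either aldol diastereomer.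

Step 10
Reactants: 17 (2E,6Z)-enoate with C12–OTBS and C9–OTBS
Product: 18 methyl (2E,6Z)-8-acetoxy-2-[(2R,3Z)-2-(TBS-oxy)-5-hydroxy-4-methylpent-3-en-1-yl]-6-methylocta-2,6-dienoate
Conditions: HF·pyridine, pyridine, THF, 0 °C
Reagents that add atoms: none
Why: Pyridine-buffered hydrogen fluoride cleaves the primary allylic silyl ether much faster than the hindered secondary one (selective desilylation), freeing only C12–OH.

Step 11
Reactants: 18 C12 allylic alcohol
Product: 20 methyl (2E,6Z)-8-acetoxy-2-[(2R,3Z)-2-(TBS-oxy)-5-chloro-4-methylpent-3-en-1-yl]-6-methylocta-2,6-dienoate, via C12 mesylate 19 (not isolated)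
Conditions: MsCl, 2,4,6-collidine, LiCl, DMF, 0 °C
Reagents that add atoms: lithium chloride, [Li+].[Cl-]
Why: The mesylate formed in situ is displaced by chloride in an SN2 reaction (mesyl chloride–lithium chloride–collidine protocol for allylic chlorides), which is known to proceed without allylic transposition or loss of Z geometry.

Step 12
Reactants: 20 C12 allylic chloride with C1–OAc
Product: 21 methyl (2E,6Z)-2-[(2R,3Z)-2-(TBS-oxy)-5-chloro-4-methylpent-3-en-1-yl]-8-hydroxy-6-methylocta-2,6-dienoate
Conditions: K2CO3 (0.2 equiv), MeOH, 0 °C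
Reagents that add atoms: none
Why: Carbonate-catalysed methanolysis (transesterification) removes the primary acetate at 0 °C faster than methanol can displace the allylic chloride and leaves the methyl ester and the silyl ether unchanged.

Step 13
Reactants: 21 hydroxy chloride (C1–OH, C12–Cl)
Product: 23 methyl (2Z,6E,9R,10Z)-9-(TBS-oxy)-3,11-dimethyl-13-oxacyclotrideca-2,6,10-triene-7-carboxylate (13-membered ether; O bridges C12 and C1), via sodium alkoxide 22 (not isolated)
Conditions: NaH (3 equiv), Bu4NI (0.2 equiv), THF, 45 °C, slow addition of 21 to 2 mM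
Reagents that add atoms: none
Why: Intramolecular Williamson etherification under high dilution, with iodide catalysis, closes the 13-membered ring by SN2 attack of the C1 alkoxide on the primary allylic C12 halide, a closure that is precedented for 13-membered bis-allylic ethers and is helped here by three ring-cis alkenes that hold the chain ends together.

Step 14
Reactants: 23 13-membered ether ester
Product: 24 [(2Z,6E,9R,10Z)-9-(TBS-oxy)-3,11-dimethyl-13-oxacyclotrideca-2,6,10-trien-7-yl]methanol
Conditions: DIBAL-H (2.5 equiv), CH2Cl2, −78 °C; Rochelle salt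
Reagents that add atoms: none
Why: DIBAL-H reduces the conjugated ester by 1,2-addition to the C7′ allylic alcohol, which will be carried through the key step as its lithium alkoxide.

Step 15
Reactants: 24 13-membered bis-allylic ether alcohol
Product: 27 (1R,2Z,6E,9R,10R)-9-(TBS-oxy)-7-(hydroxymethyl)-3-methyl-10-(prop-1-en-2-yl)cyclodeca-2,6-dien-1-ol, via lithium alkoxide 25 (not isolated), via C1-lithiated alkoxide 26 (not isolated)
Conditions: n-BuLi (3 equiv), THF, −78 → −30 °C; aq. NH4Cl
Reagents that add atoms: none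
Why: Butyllithium first forms the C7′ lithium alkoxide 25 and then lithiates the allylic α-oxy C1–H to give 26, whose α-oxy allyllithium undergoes a concerted suprafacial [2,3]-sigmatropic shift through a five-membered envelope (C1, O, C12, C11, C10) in which the C1–C10 bond forms, O–C12 breaks and C10=C11 moves to C11=C12, leaving a C1 alkoxide. The closest known reaction type is the butyllithium-induced [2,3]-Wittig ring contraction of 13-membered bis-allylic ethers to ten-membered homoallylic alcohols of the germacrane type. The ten-membered carbocycle is closed by transannular C1–C10 bond formation inside the 13-membered ring (contraction 13 → 10 through the five-centre transition state), not by an end-to-end cyclisation. C10 is controlled by C9, since on the Z alkene A1,3 strain holds C9–H near the alkene plane and C1 attacks C10 anti to the C9–OSi bond, which places the isopropenyl group trans to the silyloxy group, and C1 is controlled by the Z geometry of C10=C11 (C9 cis to C12), which favours the syn envelope and places the C1 oxygen cis to the isopropenyl group. The step needs lithiation at C1 and not at C12, which rests on the precedent of the parent ring system, on the less hindered C1–H2 (C12 is flanked by the C11 methyl and the C9 silyloxy branch) and on the C7′ alkoxide that switches off the side-chain allylic site, and it needs [2,3] and not [1,2] shift with retention of the C2=C3 geometry, which the low temperature should secure.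

Step 16
Reactants: 27 isopropenyl diol
Product: 28 (1R,2Z,6E,9R,10R)-9-(TBS-oxy)-7-(hydroxymethyl)-3-methyl-10-(propan-2-yl)cyclodeca-2,6-dien-1-ol
Conditions: H2 (1 atm), RhCl(PPh3)3 (10 mol%), benzene, rt
Reagents that add atoms: none
Why: Homogeneous hydrogenation with Wilkinson's catalyst saturates the 1,1-disubstituted isopropenyl alkene much faster than the two trisubstituted ring alkenes and creates no stereocentre.

Step 17
Reactants: 28 isopropyl diol
Product: 29 (1R,2Z,6E,9R,10R)-9-(TBS-oxy)-7-[(DMTr-oxy)methyl]-3-methyl-10-(propan-2-yl)cyclodeca-2,6-dien-1-ol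
Conditions: DMTrCl (1.1 equiv), pyridine, 0 °C → rt
Reagents that add atoms: 4,4′-dimethoxytrityl chloride, COc1ccc(cc1)C(Cl)(c1ccccc1)c1ccc(OC)cc1
Why: Tritylation with the bulky dimethoxytrityl chloride is selective for the primary allylic hydroxyl over the hindered secondary C1 hydroxyl (selective protection of a primary alcohol).

Step 18
Reactants: 29 DMTr ether with C9–OTBS
Product: 30 (1R,2Z,6E,9R,10S)-7-[(DMTr-oxy)methyl]-3-methyl-10-(propan-2-yl)cyclodeca-2,6-diene-1,9-diol
Conditions: TBAF (2 equiv), THF, rt; aq. NH4Cl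
Reagents that add atoms: none
Why: Fluoride-induced desilylation frees C9–OH while the trityl ether, which is inert to fluoride, keeps C7′ masked.

Step 19
Reactants: 30 C1,C9-diol
Product: 31 (1R,2Z,6E,9R,10S)-7-[(DMTr-oxy)methyl]-3-methyl-10-(propan-2-yl)cyclodeca-2,6-diene-1,9-diyl diacetate
Conditions: Ac2O, pyridine, DMAP (cat.), CH2Cl2, rt
Reagents that add atoms: acetic anhydride, CC(=O)OC(C)=O
Why: DMAP-catalysed acetylation esterifies both secondary hydroxyls while C7′ is still at the protected alcohol stage, so that no γ-hydroxy aldehyde or acid that could close to a lactol or lactone is ever exposed.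

Step 20
Reactants: 31 diacetate DMTr ether
Product: 32 (1R,2Z,6E,9R,10S)-7-(hydroxymethyl)-3-methyl-10-(propan-2-yl)cyclodeca-2,6-diene-1,9-diyl diacetate
Conditions: AcOH–H2O (4:1), rt
Reagents that add atoms: none
Why: Acid-catalysed SN1 solvolysis of the dimethoxytrityl ether occurs in aqueous acetic acid at room temperature, conditions under which the acetates and the ring alkenes should be stable.

Step 21
Reactants: 32 diacetate allylic alcohol
Product: 33 (1R,2Z,6E,9R,10S)-7-formyl-3-methyl-10-(propan-2-yl)cyclodeca-2,6-diene-1,9-diyl diacetate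
Conditions: MnO2 (excess), CH2Cl2, rt
Reagents that add atoms: none
Why: Manganese dioxide oxidises the only free hydroxyl, a primary allylic alcohol, to the enal without isomerising the C6=C7 bond.

Step 22
Reactants: 33 diacetate enal
Product: 34 CNP0172943.1, (1R,2Z,6E,9R,10S)-1,9-bis(acetyloxy)-3-methyl-10-(propan-2-yl)cyclodeca-2,6-diene-7-carboxylic acid (plan locants)
Conditions: NaClO2, NaH2PO4, 2-methyl-2-butene, t-BuOH–H2O, 0 °C → rt
Reagents that add atoms: sodium chlorite, [Na+].[O-]Cl=O
Why: Pinnick oxidation with chlorite and 2-methyl-2-butene as hypochlorite scavenger converts the enal into the acid without affecting the alkenes or the acetates.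

**Compound list**

1 | propargyl alcohol (prop-2-yn-1-ol) | C#CCO | starting material
2 | bromomagnesium (Z)-3-(bromomagnesio)-2-methylprop-2-en-1-olate | Br[Mg]/C=C(/C)CO[Mg]Br | intermediate (not isolated)
3 | (Z)-3-iodo-2-methylprop-2-en-1-ol | I/C=C(/C)CO | intermediate
4 | (Z)-tert-butyl[(3-iodo-2-methylprop-2-en-1-yl)oxy]dimethylsilane | I/C=C(/C)CO[Si](C)(C)C(C)(C)C | intermediate
5 | methyl 4-chloro-4-oxobutanoate | COC(=O)CCC(Cl)=O | starting material
6 | (Z)-[3-(TBS-oxy)-2-methylprop-1-en-1-yl]lithium | [Li]/C=C(/C)CO[Si](C)(C)C(C)(C)C | intermediate (not isolated)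
7 | (Z)-[3-(TBS-oxy)-2-methylprop-1-en-1-yl]zinc chloride | Cl[Zn]/C=C(/C)CO[Si](C)(C)C(C)(C)C | intermediate (not isolated)
8 | methyl (Z)-7-(TBS-oxy)-6-methyl-4-oxohept-5-enoate | COC(=O)CCC(=O)/C=C(/C)CO[Si](C)(C)C(C)(C)C | intermediate
9 | methyl (4R,5Z)-7-(TBS-oxy)-4-hydroxy-6-methylhept-5-enoate | COC(=O)CC[C@@H](O)/C=C(/C)CO[Si](C)(C)C(C)(C)C | intermediate
10 | methyl (4R,5Z)-4,7-bis(TBS-oxy)-6-methylhept-5-enoate (C7′, C7–C12 unit) | COC(=O)CC[C@@H](O[Si](C)(C)C(C)(C)C)/C=C(/C)CO[Si](C)(C)C(C)(C)C | intermediate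
11 | neryl acetate, (2Z)-3,7-dimethylocta-2,6-dien-1-yl acetate | CC(=O)OC/C=C(/C)CCC=C(C)C | starting material
12 | (2Z)-6,7-epoxy-3,7-dimethyloct-2-en-1-yl acetate (racemic at the epoxide) | CC(=O)OC/C=C(/C)CCC1OC1(C)C | intermediate
13 | (2Z)-3-methyl-6-oxohex-2-en-1-yl acetate (C1–C6 aldehyde) | CC(=O)OC/C=C(/C)CCC=O | intermediate
14 | lithium enolate of 10 (enolate geometry undefined) | COC(O[Li])=CC[C@@H](O[Si](C)(C)C(C)(C)C)/C=C(/C)CO[Si](C)(C)C(C)(C)C | intermediate (not isolated)
15 | methyl (6Z)-8-acetoxy-2-[(2R,3Z)-2,5-bis(TBS-oxy)-4-methylpent-3-en-1-yl]-3-hydroxy-6-methyloct-6-enoate (mixture at C6 and C7) | COC(=O)C(C(O)CC/C(C)=C\COC(C)=O)C[C@@H](O[Si](C)(C)C(C)(C)C)/C=C(/C)CO[Si](C)(C)C(C)(C)C | intermediate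
16 | C6 methanesulfonate of 15 | COC(=O)C(C(OS(C)(=O)=O)CC/C(C)=C\COC(C)=O)C[C@@H](O[Si](C)(C)C(C)(C)C)/C=C(/C)CO[Si](C)(C)C(C)(C)C | intermediate (not isolated)
17 | methyl (2E,6Z)-8-acetoxy-2-[(2R,3Z)-2,5-bis(TBS-oxy)-4-methylpent-3-en-1-yl]-6-methylocta-2,6-dienoate | COC(=O)/C(=C/CC/C(C)=C\COC(C)=O)C[C@@H](O[Si](C)(C)C(C)(C)C)/C=C(/C)CO[Si](C)(C)C(C)(C)C | intermediate
18 | methyl (2E,6Z)-8-acetoxy-2-[(2R,3Z)-2-(TBS-oxy)-5-hydroxy-4-methylpent-3-en-1-yl]-6-methylocta-2,6-dienoate | COC(=O)/C(=C/CC/C(C)=C\COC(C)=O)C[C@@H](O[Si](C)(C)C(C)(C)C)/C=C(/C)CO | intermediate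
19 | C12 methanesulfonate of 18 | COC(=O)/C(=C/CC/C(C)=C\COC(C)=O)C[C@@H](O[Si](C)(C)C(C)(C)C)/C=C(/C)COS(C)(=O)=O | intermediate (not isolated)
20 | methyl (2E,6Z)-8-acetoxy-2-[(2R,3Z)-2-(TBS-oxy)-5-chloro-4-methylpent-3-en-1-yl]-6-methylocta-2,6-dienoate | COC(=O)/C(=C/CC/C(C)=C\COC(C)=O)C[C@@H](O[Si](C)(C)C(C)(C)C)/C=C(/C)CCl | intermediate
21 | methyl (2E,6Z)-2-[(2R,3Z)-2-(TBS-oxy)-5-chloro-4-methylpent-3-en-1-yl]-8-hydroxy-6-methylocta-2,6-dienoate | COC(=O)/C(=C/CC/C(C)=C\CO)C[C@@H](O[Si](C)(C)C(C)(C)C)/C=C(/C)CCl | intermediate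
22 | sodium C1 alkoxide of 21 | COC(=O)/C(=C/CC/C(C)=C\CO[Na])C[C@@H](O[Si](C)(C)C(C)(C)C)/C=C(/C)CCl | intermediate (not isolated)
23 | methyl (2Z,6E,9R,10Z)-9-(TBS-oxy)-3,11-dimethyl-13-oxacyclotrideca-2,6,10-triene-7-carboxylate (ring O–C1…C12) | O1C/C=C(/C)CC/C=C(/C(=O)OC)C[C@@H](O[Si](C)(C)C(C)(C)C)/C=C(C)\C1 | intermediate
24 | [(2Z,6E,9R,10Z)-9-(TBS-oxy)-3,11-dimethyl-13-oxacyclotrideca-2,6,10-trien-7-yl]methanol (key-step precursor) | O1C/C=C(/C)CC/C=C(/CO)C[C@@H](O[Si](C)(C)C(C)(C)C)/C=C(C)\C1 | intermediate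
25 | lithium C7′ alkoxide of 24 | O1C/C=C(/C)CC/C=C(/CO[Li])C[C@@H](O[Si](C)(C)C(C)(C)C)/C=C(C)\C1 | intermediate (not isolated)
26 | C1-lithiated lithium alkoxide of 24 (configuration at C1 undefined) | O1C([Li])/C=C(/C)CC/C=C(/CO[Li])C[C@@H](O[Si](C)(C)C(C)(C)C)/C=C(C)\C1 | intermediate (not isolated)
27 | (1R,2Z,6E,9R,10R)-9-(TBS-oxy)-7-(hydroxymethyl)-3-methyl-10-(prop-1-en-2-yl)cyclodeca-2,6-dien-1-ol (C1–OH cis to isopropenyl, C9–O trans) | O[C@@H]1/C=C(/C)CC/C=C(/CO)C[C@@H](O[Si](C)(C)C(C)(C)C)[C@@H]1C(C)=C | intermediate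
28 | (1R,2Z,6E,9R,10R)-9-(TBS-oxy)-7-(hydroxymethyl)-3-methyl-10-(propan-2-yl)cyclodeca-2,6-dien-1-ol | O[C@@H]1/C=C(/C)CC/C=C(/CO)C[C@@H](O[Si](C)(C)C(C)(C)C)[C@@H]1C(C)C | intermediate
29 | (1R,2Z,6E,9R,10R)-9-(TBS-oxy)-7-[(DMTr-oxy)methyl]-3-methyl-10-(propan-2-yl)cyclodeca-2,6-dien-1-ol | O[C@@H]1/C=C(/C)CC/C=C(/COC(c2ccccc2)(c2ccc(OC)cc2)c2ccc(OC)cc2)C[C@@H](O[Si](C)(C)C(C)(C)C)[C@@H]1C(C)C | intermediate
30 | (1R,2Z,6E,9R,10S)-7-[(DMTr-oxy)methyl]-3-methyl-10-(propan-2-yl)cyclodeca-2,6-diene-1,9-diol | O[C@@H]1/C=C(/C)CC/C=C(/COC(c2ccccc2)(c2ccc(OC)cc2)c2ccc(OC)cc2)C[C@@H](O)[C@@H]1C(C)C | intermediate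
31 | (1R,2Z,6E,9R,10S)-7-[(DMTr-oxy)methyl]-3-methyl-10-(propan-2-yl)cyclodeca-2,6-diene-1,9-diyl diacetate | CC(=O)O[C@@H]1/C=C(/C)CC/C=C(/COC(c2ccccc2)(c2ccc(OC)cc2)c2ccc(OC)cc2)C[C@@H](OC(C)=O)[C@@H]1C(C)C | intermediate
32 | (1R,2Z,6E,9R,10S)-7-(hydroxymethyl)-3-methyl-10-(propan-2-yl)cyclodeca-2,6-diene-1,9-diyl diacetate | CC(=O)O[C@@H]1/C=C(/C)CC/C=C(/CO)C[C@@H](OC(C)=O)[C@@H]1C(C)C | intermediate
33 | (1R,2Z,6E,9R,10S)-7-formyl-3-methyl-10-(propan-2-yl)cyclodeca-2,6-diene-1,9-diyl diacetate | CC(=O)O[C@@H]1/C=C(/C)CC/C=C(/C=O)C[C@@H](OC(C)=O)[C@@H]1C(C)C | intermediate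
34 | CNP0172943.1, (1R,2Z,6E,9R,10S)-1,9-bis(acetyloxy)-3-methyl-10-(propan-2-yl)cyclodeca-2,6-diene-7-carboxylic acid (plan locants) | CC(=O)O[C@@H]1/C=C(/C)CC/C=C(/C(=O)O)C[C@@H](OC(C)=O)[C@@H]1C(C)C | target

**Step count and risks**

Total: 22 steps. Longest linear sequence: 20 steps (steps 1–5, then 8–22, from propargyl alcohol).

Steps most likely to fail:

1. Step 15. Lithiation may occur at C12 in competition with C1 (and would then be followed by loss of silanolate from C9), or C1 may add to the wrong face of C10. The fallback forms the same C1–C10 bond by an intramolecular Nozaki–Hiyama allylation and so needs neither the ether nor a carbanion at C1. It sets out from hydroxy chloride 21: MnO2 would oxidise C1–OH to the (2Z)-enal F1. CrCl2 in THF at high dilution would turn the allylic chloride into an allylchromium species that adds through its γ-carbon C10 to the C1 aldehyde, closing the ten-membered ring as the isopropenyl hydroxy ester F2, which by the usual anti preference of allylchromium additions is expected to be the C1 epimer. Mitsunobu inversion with benzoic acid would give the (1R)-benzoate F3, and DIBAL-H would cleave the benzoate and reduce the methyl ester, coming back to the route at diol 27.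

2. Step 13. Intermolecular O-alkylation (oligomerisation) may outrun ring closure because the C12 chloride, flanked by the C11 methyl and the C9 silyloxy branch, is a hindered electrophile, and the alkoxide may add to the enoate instead. The fallback exchanges the roles of the two chain ends, so that an unhindered neryl-type C1 chloride is attacked by the C12 alkoxide. It sets out from enoate 17: carbonate-catalysed methanolysis would give the C1 alcohol F4; mesyl chloride, lithium chloride and collidine would give the C1 chloride F5; buffered HF·pyridine would free C12–OH to give the hydroxy chloride F6. Its alkoxide (NaH, THF, high dilution, kept cold to avoid O-to-O silyl transfer from C9) would be cyclised, coming back to the route at 13-membered ether 23.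

3. Step 9. Geometric control in the elimination may be incomplete, giving E/Z mixtures at C6=C7. The fallback builds the alkene by Horner–Wadsworth–Emmons olefination instead of aldol–elimination. It sets out from ester 10: its lithium enolate would be C-phosphorylated (LDA; ClP(OEt)2; then H2O2) to the α-phosphono ester F7, whose sodium salt with aldehyde 13 (NaH, THF) should give the E enoate directly, coming back to the route at 17 and making step 8 unnecessary.

**Further compounds**

F1 | step 15 | methyl (2E,6Z)-2-[(2R,3Z)-2-(TBS-oxy)-5-chloro-4-methylpent-3-en-1-yl]-6-methyl-8-oxoocta-2,6-dienoate (C1 enal) | COC(=O)/C(=C/CC/C(C)=C\C=O)C[C@@H](O[Si](C)(C)C(C)(C)C)/C=C(/C)CCl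
F2 | step 15 | methyl (1S,2Z,6E,9R,10R)-9-(TBS-oxy)-1-hydroxy-3-methyl-10-(prop-1-en-2-yl)cyclodeca-2,6-diene-7-carboxylate (plan locants; C1 epimer) | O[C@H]1/C=C(/C)CC/C=C(/C(=O)OC)C[C@@H](O[Si](C)(C)C(C)(C)C)[C@@H]1C(C)=C
F3 | step 15 | methyl (1R,2Z,6E,9R,10R)-1-(benzoyloxy)-9-(TBS-oxy)-3-methyl-10-(prop-1-en-2-yl)cyclodeca-2,6-diene-7-carboxylate (plan locants) | O=C(O[C@@H]1/C=C(/C)CC/C=C(/C(=O)OC)C[C@@H](O[Si](C)(C)C(C)(C)C)[C@@H]1C(C)=C)c1ccccc1
F4 | step 13 | methyl (2E,6Z)-2-[(2R,3Z)-2,5-bis(TBS-oxy)-4-methylpent-3-en-1-yl]-8-hydroxy-6-methylocta-2,6-dienoate | COC(=O)/C(=C/CC/C(C)=C\CO)C[C@@H](O[Si](C)(C)C(C)(C)C)/C=C(/C)CO[Si](C)(C)C(C)(C)C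
F5 | step 13 | methyl (2E,6Z)-2-[(2R,3Z)-2,5-bis(TBS-oxy)-4-methylpent-3-en-1-yl]-8-chloro-6-methylocta-2,6-dienoate | COC(=O)/C(=C/CC/C(C)=C\CCl)C[C@@H](O[Si](C)(C)C(C)(C)C)/C=C(/C)CO[Si](C)(C)C(C)(C)C
F6 | step 13 | methyl (2E,6Z)-8-chloro-2-[(2R,3Z)-2-(TBS-oxy)-5-hydroxy-4-methylpent-3-en-1-yl]-6-methylocta-2,6-dienoate | COC(=O)/C(=C/CC/C(C)=C\CCl)C[C@@H](O[Si](C)(C)C(C)(C)C)/C=C(/C)CO
F7 | step 9 | methyl (4R,5Z)-4,7-bis(TBS-oxy)-2-(diethoxyphosphoryl)-6-methylhept-5-enoate (mixture at C2) | COC(=O)C(P(=O)(OCC)OCC)C[C@@H](O[Si](C)(C)C(C)(C)C)/C=C(/C)CO[Si](C)(C)C(C)(C)C
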